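In a one-step world every Z turns over on its own, so the rate follows the charge of Z and the order in Z is 1. I took that as the zero of my scale.

| flask | J | G | Z | remark |
|---|---|---|---|---|
| teal | 2 M | 0.28 M | 0.5 mol% | run made earlier |
| red | 2 M | 0.44 M | 0.5 mol% | run made earlier |
| flask | 2.0 M | 0.200 M | 0.5 mol% |  |

| run | time / min | X / % |
|---|---|---|
| teal | 0.500 | 34 |
| teal | 1.00 | 65 |
| teal | 1.33 | 81 |
| teal | 2.00 | 85 |
| teal | 2.50 | 84 |
| red | 0.500 | 39 |
| red | 1.00 | 66 |
| red | 1.33 | 73 |
| red | 2.00 | 79 |
| red | 2.50 | 82 |

(standard deviation of a reading: 2 percentage points)

- apparent order in Z when 5.0% of the J are converted (percent change of the rate of making X for one percent more Z charged)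

- what was read earlier has a scatter of 2 percentage points, one standard deviation
- no earlier run changes the charge of Z; that part of a forecast is a guess

Both earlier runs started straight. I read their first points as turnovers per Z:

146 min⁻¹ on average.

Then the curves bent and levelled. Teal ended at 84% and red at 82%. I read each level as the J left after J takes G one to one, which gives 86.0% for teal and 78.0% for red. This is a rough rule, given the scatter. For the flask the level is:

90.0%

I carried one quantity, the knee time: the time the straight start takes to reach the level.

knee time = level / (loading × turnovers per Z) = 1.23 min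

For teal the same reckoning gave 1.18 min, and teal read 81% at 1.33 min. So I drew the flask straight up to its level, then flat. No earlier run changes Z, so an order of 1 stayed my guess.

The forecast gave 1, within 0.6 to 1.25, saying “The catalyst looks saturated with substrate”.

The flask gave 0.95.

    J + Z → D (k = 8.58 M⁻¹ s⁻¹)
    D → L (k = 3.31 s⁻¹)
    L → Z + X (k = 263 s⁻¹)
    J + G → E (k = 4.58 M⁻¹ s⁻¹)

At 0.590 min the flask's Z had a half-life of 0.090 s against J, shorter than the 0.21 s of D. At 0.400 min D was the flask's resting state: it held 74.5% of the catalyst, more than the 24.5% of Z and the 0.938% of L. My straight line put half the turnover at 0.615 min, and the last step had done half of its turnover by 0.595 min. At 4.00 min the flask held 90.0% X and 10.0% E.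

The numbers in the tables come from a simulation with made-up constants; scatter was added.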